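**Open questions.** 3 questions stood open on this flask, and the earlier dawn run was what I had to answer them from.

- dawn: X 34 mM; D 14 mM; E 170 mM; run made earlier
- flask: X 34 mM; D 27.2 mM; E 170 mM; time 15 d

dawn run (percent of the X charged)

| time / d | Q / % | Z / % |
|---|---|---|
| 0.333 | 11 | 49 |
| 0.833 | 13 | 74 |
| 1.67 | 15 | 81 |
| 2.50 | 19 | 82 |
| 3.00 | 16 | 85 |
| 5.00 | 14 | 83 |

(each reading ± 1.5 percentage points)

- a reading or a percentage of Q counts all its forms, free or not

- ratio of Q to Z at 8.0 min
- ratio of Q to Z at 15 d
- which of Q and Z there is more of at 15 d

**Bench rule.** At 5.00 d the dawn run held Z worth 2.02 times the D charged, so I did not take D as a partner of Z. Pooled over the 6 readings, Q to Z read 0.194. My own assumption was that Q takes D and Z takes E, so the ratio follows D over E. Dividing the reading by the dawn charge ratio gave a selectivity factor of 2.35, the ratio of Q to Z per unit of D charged over E charged. For this flask it gave 0.377.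

**Its border.** The rule treats D as staying at its charge, yet each Q would spend one D. Counting the X charged as ending in Q and Z, the ratios and the charges gave a reckoned spent fraction of D of 39.4% for the dawn run and 34.2% for this flask. The factor was read with that drift inside it, so I trusted it for flasks spending a fraction of D near the dawn one, and not beyond.

**The forecast.** It gave 0.25 (range 0.14 to 0.45) at the early time, 0.23 (range 0.1 to 0.45) at the late time, and Z ahead. It wrote “If only the Q path uses D, the ratio approaches 0.37”, but chose a lower value, whereas my reckoning stayed with the proportional case.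

**The flask.** The ratio came out at 0.438 at 8.0 min and 0.411 at 15 d, with Z ahead at 70.9%. The forecast's late ratio was low by a factor of 1.79. My 0.377 lay a little below the late ratio, and 36.4% of the D charged was gone from this flask at 15 d.

    D + G → Q (k = 3700 M⁻¹ h⁻¹)
    E + Q ⇌ J, settled at all times (K = 11.0 M⁻¹)
    E + G → Z (k = 1400 M⁻¹ h⁻¹)
    E ⇌ L (K = 0.0970, k = 0.760 h⁻¹)
    X ⇌ G (K = 0.190, k = 0.110 h⁻¹)

**The split.** At 0.263 d in this flask, close to the 0.271 d by which half of the turnover to Z was done, E used G 2.4 times as fast as D did. Q was then forming at 0.412 of the rate of Z, against the 0.411 that stood at the end.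

**Second flask.** The neighbour with 58 mM of X keeps both charges of D and E, so the factor again gives 0.377, now with a reckoned 58.3% of D spent, beyond the dawn fraction. The computed neighbour gives 0.371 at its end, with 57.7% of its D spent.

The data were computed with made-up constants; the scatter is artificial.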